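## Analysis of the target

The target 17 is an isoflavone: a 4H-chromen-4-one (ring A fused to the pyranone ring C) with a methoxyl on C7 and the aryl ring B on C3. Ring B is a contiguously tetrasubstituted benzene. C1' is bonded to C3, C2' carries a methoxyl, and C3'–C4' is fused to a 2,2-dimethyl-2H-pyran whose carbon C4'' sits on C3' and whose oxygen sits on C4' (C2'' is the CMe2 carbon, C3''=C4'' the double bond). There is no stereocentre, so the problem is purely one of constitution. The main difficulty is the angular fusion: C3' lies between the oxygens on C2' and C4', and an annulation onto a free 4'-phenol would have to choose C3' over the open C5'. The second difficulty is the C3–C1' bond, which joins ring C to an arene carbon with an ortho methoxyl. Sensitive groups are the styrene-like C3''=C4'' double bond (hydrogenation, strong acid, electrophilic oxidants), the chromone C2=C3 enone (ring opening by hard nucleophilic base) and the aryl methyl ethers (strong Lewis acids). The plan rests on one feature: C3' carries a single carbon, C4'', ortho to the C4' oxygen, so a ring B precursor with a formyl group on C3' and a free hydroxyl on C4' (a salicylaldehyde) has the angular regiochemistry built in before the pyran exists.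

## Retrosynthetic reasoning

**Ring C, O1–C2.** 17 is cut at O1–C2, with C2 returned to the aldehyde level. The retron is the 2-hydroxyphenyl β-keto aldehyde 15, which closes to the hemiacetal 16 and dehydrates. A free ortho-hydroxyl would interfere while the keto aldehyde is built, so 15 is carried as its methoxymethyl ether 14. One acid treatment then unmasks the phenol and closes the ring. The forward step forms only a C–O bond and is driven by formation of the aromatic pyranone.

**C3–C4, by a 1,2-aroyl shift.** In 14 the carbon bearing ring B (future C3) is bonded to the aroyl carbon (future C4) and the formyl carbon (future C2). Cutting C3–C4 and returning the aroyl group to the formyl carbon maps 14 onto the trans-epoxy ketone 13. This turns the C3–C1' bond problem into carbonyl chemistry on a one-carbon substituent at C1'. The forward reaction must ionise the Cβ–O bond of the epoxide, which the ortho and para oxygens of ring B favour, and migrate aroyl rather than hydride.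

**Epoxide oxygen.** Removing the epoxide oxygen from 13 gives the (E)-enone 12. A nucleophilic epoxidation is chosen because it attacks only the electron-poor enone. An electrophilic oxidant would attack the electron-rich C3''=C4'' alkene first.

**Cα=Cβ.** The enone double bond of 12 is cut into the methyl ketone 10 and the non-enolisable aldehyde 8. This is the convergent step: 10 carries ring A and 8 carries ring B with the finished chromene.

**Protecting group.** 10 comes from the hydroxy ketone 9 by O-protection. An acetal ether is chosen because it survives base and peroxide and leaves under mild acid, which the chromene tolerates; hydrogenolysis is excluded by C3''=C4''.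

**C1'–CHO.** The formyl group of 8 is removed to give the aryllithium 7 and, behind it, the bromide 6. The bromine marks C1' through the chromene-forming step and is exchanged at low temperature.

**Pyran ring, C3''–C4'' and O–C2'' (key disconnection).** 6 is cut at C3''–C4'' and at O–C2''. This leads through the ortho-quinone methide 5 and the aminophenol 4 back to the salicylaldehyde 2 and the alkenylboronic acid 3. The cut is made here and not at C3'–C4'' because C4'' is then already attached to C3' as the formyl carbon, so no C3' versus C5' choice arises. The forward reaction must transfer the alkenyl group to the formyl carbon and then close the oxatriene.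

**C1'–Br.** 2 is cut at the C–Br bond to the commercial salicylaldehyde 1. The forward bromination must go para to the free hydroxyl, which is also ortho to the methoxyl.

## Alternatives that were turned down

**Alternative 1: ring C through a 4-hydroxycoumarin.**
- Disconnection: O1–C2 and C4–C4a of ring C, with ring C first made at the coumarin oxidation pattern.
- Forward key step: thermal condensation of 3-methoxyphenol A2 with the activated arylmalonate A3. The aryl ester forms first, then an aryloxycarbonyl ketene acylates ring A para to its methoxyl, giving the 3-aryl-4-hydroxycoumarin A1.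
- For: two ring C bonds form in one operation, ring A needs no protecting group, and the site of acylation on A2 is dependable. On these points it is stronger than the chalcone sequence chosen here.
- Against: A1 has its carbonyls transposed relative to 17. C2 must be reduced to a CH and C4 kept as the ketone, which requires masking the acidic 4-hydroxyl, partial reduction of the lactone and dehydration, with over-reduction of the emerging enone a constant risk. The ketene is generated at high temperature in the presence of the chromene. A3 must itself be made from the bromide 6 by a C-arylation and an ester exchange, so the angular chromene still has to be solved first.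
- Comparison: it is a longer endgame built on the same ring B. The chosen route keeps every ring C carbon at its final oxidation level after one epoxidation and uses no late hydride reduction.

**Alternative 2: ring B by Danheiser benzannulation on the chromone.**
- Disconnection: C1'–C2', C2'–C3' and C4'–C5' of ring B, which is grown on a preformed chromone.
- Forward key step: irradiation of the diazoketone A5 gives a vinylketene by Wolff rearrangement. It adds to the siloxyalkyne A6 in a [2+2] sense, and 4π opening followed by 6π closure on heating gives the phenol A4, with prenyl on C3', hydroxyl on C2' and silyloxy on C4'.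
- For: the whole substitution pattern of ring B is written into the two partners and the two oxygens are differentiated from the start. No electrophilic substitution is needed at all, and the C3–C1' bond exists from the beginning. On regiocontrol it is as strong as or stronger than the chosen route, which depends on one bromination whose selectivity the structure does not enforce.
- Against: A5 and A6 each need several steps and are sensitive. Irradiating a chromone enone invites photocycloaddition at C2=C3, and the nucleophilic ynol ether can add to chromone C2. After A4, three more operations remain: methylation of a hindered hydroxyl, desilylation and oxidative cyclization of the prenyl phenol to the chromene.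
- Comparison: it is clearly longer, and its risk is spread over several steps. The chosen route offers a short sequence from commercial arenes, with the pyran formed directly at the chromene oxidation level.

**Alternative 3: ring B as a cyclohexane-1,3-dione.**
- Disconnection: the same two pyran bonds, C3'–C4'' and O–C2'', but made on a non-aromatic ring B.
- Forward key step: cyclohexane-1,3-dione A8 condenses at its C2 with 3-methylbut-2-enal A9, and the 1-oxatriene closes by oxa-6π electrocyclization to the dihydrochromenone A7.
- For: A8 is symmetric and has one nucleophilic carbon, so no angular or linear question arises. The annulation needs neither boron nor an amine adduct and is among the most dependable chromenylations. On precedent and robustness of the key step it is stronger than the chosen one.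
- Against: A7 lacks the aromaticity of ring B, the substituent on C1' and the O-methyl on C2'. It would need functionalization α to the ketone, dehydrogenation to the phenol in the presence of the oxidisable chromene alkene, and methylation of a hindered phenol before reaching the equivalent of aldehyde 8.
- Comparison: at least three extra steps and two changes of oxidation state on ring B. The chosen route uses the same pericyclic closure on an arene that already carries the O-methyl, the free hydroxyl and the C1' bromine, so nothing has to be adjusted afterwards.

Key step: step 2

## Route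

Assumption: 1, 3 and 9 are taken as commercial. The target is achiral, so the stereocentres that appear in 4, 11, 13, 14, 15 and 16 are racemic, need no control and are all gone in 17.

Step 1
Reactants: 1 2-hydroxy-6-methoxybenzaldehyde
Product: 2 3-bromo-6-hydroxy-2-methoxybenzaldehyde
Conditions: NBS (1.0 equiv), MeCN, 0 °C → rt
Reagents that add atoms: N-bromosuccinimide, O=C1CCC(=O)N1Br
Why: Electrophilic aromatic bromination; the free hydroxyl is the strongest donor and directs para, to the position that is also ortho to the methoxyl, while its chelation to the formyl group makes delivery of bromine to the ortho position less likely. One equivalent at low temperature in a polar solvent should limit dibromination.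

Step 2
Reactants: 2 3-bromo-6-hydroxy-2-methoxybenzaldehyde; 3 (2-methylprop-1-en-1-yl)boronic acid
Product: 6 6-bromo-5-methoxy-2,2-dimethyl-2H-chromene, via Petasis aminophenol 4 (not isolated), via ortho-quinone methide 5 (not isolated)
Conditions: Bn2NH (0.2 equiv), 3 (1.5 equiv), 1,4-dioxane, 90 °C
Reagents that add atoms: none
Why: The amine condenses with the formyl group of 2 to an iminium ion while the neighbouring phenoxide binds the boron of 3 as a tetracoordinate boronate. From this ate complex the alkenyl group migrates intramolecularly to the iminium carbon (borono-Mannich or Petasis step), which forms C3''–C4'' and gives 4. At 90 °C the ortho-hydroxybenzylamine 4 expels Bn2NH and becomes the ortho-quinone methide 5, a 1-oxatriene. Thermal disrotatory oxa-6π electrocyclization of the Z isomer of 5 forms O–C2'' and closes the six-membered pyran (a pericyclic closure, formally 6-endo), regaining the aromaticity of ring B; the E isomer is returned to 4 by reversible re-addition of the amine. The closest known reaction type is the amine-catalysed condensation of salicylaldehydes with alkenylboronic acids to 2H-chromenes, here run with a β,β-dimethylalkenyl boronic acid so that C2'' becomes quaternary. No stereocentre is formed, since C2'' carries two methyl groups and the racemic centre of 4 is lost in 5. No arene regioselectivity is needed, because C4'' is the formyl carbon that already sits on C3'; the only selectivity required, transfer to the iminium carbon, is secured by the boronate being tethered to the adjacent phenoxide. The aryl bromide, the methoxyl and the product alkene are inert to these conditions.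

Step 3
Reactants: 6 6-bromo-5-methoxy-2,2-dimethyl-2H-chromene
Product: 8 5-methoxy-2,2-dimethyl-2H-chromene-6-carbaldehyde, via aryllithium 7 (not isolated)
Conditions: n-BuLi, THF, −78 °C; DMF, −78 °C → rt; H2O
Reagents that add atoms: N,N-dimethylformamide, CN(C)C=O
Why: Bromine–lithium exchange at −78 °C is much faster than any addition to the styrene-like alkene, and the ortho methoxyl stabilises 7. Formylation with DMF (Bouveault reaction) gives the aldehyde when the hemiaminal alkoxide collapses on aqueous work-up.

Step 4
Reactants: 9 1-(2-hydroxy-4-methoxyphenyl)ethan-1-one (paeonol)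
Product: 10 1-[4-methoxy-2-(methoxymethoxy)phenyl]ethan-1-one
Conditions: NaH, DMF, 0 °C; MeOCH2Cl, 0 °C → rt
Reagents that add atoms: chloromethyl methyl ether, COCCl
Why: Williamson-type O-alkylation; NaH breaks the intramolecular hydrogen bond and deprotonates the phenol in preference to the far less acidic methyl ketone. The phenoxide is then alkylated on oxygen by the reactive α-chloro ether.

Step 5
Reactants: 8 5-methoxy-2,2-dimethyl-2H-chromene-6-carbaldehyde; 10 1-[4-methoxy-2-(methoxymethoxy)phenyl]ethan-1-one
Product: 12 (2E)-1-[4-methoxy-2-(methoxymethoxy)phenyl]-3-(5-methoxy-2,2-dimethyl-2H-chromen-6-yl)prop-2-en-1-one, via aldol adduct 11 (not isolated)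
Conditions: KOH, EtOH/H2O, rt
Reagents that add atoms: none
Why: Claisen–Schmidt condensation; the enolate of 10 adds to the non-enolisable aldehyde 8 and E1cB dehydration of 11 gives the conjugated enone with the thermodynamically favoured E geometry. The acetal ether and the chromene are stable to aqueous alkali.

Step 6
Reactants: 12 (2E)-1-[4-methoxy-2-(methoxymethoxy)phenyl]-3-(5-methoxy-2,2-dimethyl-2H-chromen-6-yl)prop-2-en-1-one
Product: 13 rac-[(2S,3R)-3-(5-methoxy-2,2-dimethyl-2H-chromen-6-yl)oxiran-2-yl][4-methoxy-2-(methoxymethoxy)phenyl]methanone (trans-epoxide)
Conditions: 30% aq H2O2, NaOH, MeOH/THF, 0 °C → rt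
Reagents that add atoms: hydrogen peroxide, OO
Why: Weitz–Scheffer nucleophilic epoxidation; hydroperoxide adds in conjugate fashion and the enolate closes onto the O–O bond, with bond rotation in the enolate leading to the trans-epoxide as a racemate whose two centres are erased in steps 7 and 8. The electron-rich C3''=C4'' alkene does not react with a nucleophilic oxidant.

Step 7
Reactants: 13 rac-[(2S,3R)-3-(5-methoxy-2,2-dimethyl-2H-chromen-6-yl)oxiran-2-yl][4-methoxy-2-(methoxymethoxy)phenyl]methanone
Product: 14 3-[4-methoxy-2-(methoxymethoxy)phenyl]-2-(5-methoxy-2,2-dimethyl-2H-chromen-6-yl)-3-oxopropanal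
Conditions: BF3·OEt2 (0.5 equiv), CH2Cl2, −20 → 0 °C, short contact; aq NaHCO3
Reagents that add atoms: none
Why: Lewis-acid-promoted Meinwald-type rearrangement of an α,β-epoxy ketone with 1,2-aroyl shift, as known for chalcone oxides; the Cβ–O bond ionises to a benzylic cation stabilised by the ortho methoxyl and the para pyran oxygen, the aroyl group migrates from Cα to Cβ and Cα becomes the formyl carbon. The product is an enolisable β-keto aldehyde, so its single centre has no fixed configuration; any 17 already formed by loss of the acetal is carried into step 8.

Step 8
Reactants: 14 3-[4-methoxy-2-(methoxymethoxy)phenyl]-2-(5-methoxy-2,2-dimethyl-2H-chromen-6-yl)-3-oxopropanal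
Product: 17 7-methoxy-3-(5-methoxy-2,2-dimethyl-2H-chromen-6-yl)-4H-chromen-4-one, via free phenol 15 (not isolated), via 2-hydroxyisoflavanone 16 (not isolated)
Conditions: conc. HCl (cat.), MeOH/THF, 40 °C
Reagents that add atoms: none
Why: Acid-catalysed methanolysis of the methoxymethyl acetal frees the phenol 15, which adds to the formyl group (6-exo-trig hemiacetal formation) to give 16. Acid-catalysed dehydration then gives the aromatic 4-pyranone, which drives the sequence; dilute acid at moderate temperature should leave the chromene alkene intact.

## Compound list

1 | 2-hydroxy-6-methoxybenzaldehyde | COc1cccc(O)c1C=O | starting material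
2 | 3-bromo-6-hydroxy-2-methoxybenzaldehyde | COc1c(Br)ccc(O)c1C=O | intermediate
3 | (2-methylprop-1-en-1-yl)boronic acid | CC(C)=CB(O)O | starting material
4 | 4-bromo-2-[1-(dibenzylamino)-3-methylbut-2-en-1-yl]-3-methoxyphenol (racemic, not isolated) | COc1c(Br)ccc(O)c1C(C=C(C)C)N(Cc1ccccc1)Cc1ccccc1 | intermediate
5 | (6Z)-4-bromo-5-methoxy-6-(3-methylbut-2-en-1-ylidene)cyclohexa-2,4-dien-1-one (ortho-quinone methide, not isolated) | CC(C)=C/C=C1\C(=O)C=CC(Br)=C1OC | intermediate
6 | 6-bromo-5-methoxy-2,2-dimethyl-2H-chromene | COc1c(Br)ccc2OC(C)(C)C=Cc12 | intermediate
7 | (5-methoxy-2,2-dimethyl-2H-chromen-6-yl)lithium (not isolated) | COc1c([Li])ccc2OC(C)(C)C=Cc12 | intermediate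
8 | 5-methoxy-2,2-dimethyl-2H-chromene-6-carbaldehyde | COc1c(C=O)ccc2OC(C)(C)C=Cc12 | intermediate
9 | 1-(2-hydroxy-4-methoxyphenyl)ethan-1-one (paeonol) | CC(=O)c1ccc(OC)cc1O | starting material
10 | 1-[4-methoxy-2-(methoxymethoxy)phenyl]ethan-1-one | CC(=O)c1ccc(OC)cc1OCOC | intermediate
11 | 3-hydroxy-1-[4-methoxy-2-(methoxymethoxy)phenyl]-3-(5-methoxy-2,2-dimethyl-2H-chromen-6-yl)propan-1-one (racemic, not isolated) | COCOc1cc(OC)ccc1C(=O)CC(O)c1ccc2OC(C)(C)C=Cc2c1OC | intermediate
12 | (2E)-1-[4-methoxy-2-(methoxymethoxy)phenyl]-3-(5-methoxy-2,2-dimethyl-2H-chromen-6-yl)prop-2-en-1-one | COCOc1cc(OC)ccc1C(=O)/C=C/c1ccc2OC(C)(C)C=Cc2c1OC | intermediate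
13 | rac-[(2S,3R)-3-(5-methoxy-2,2-dimethyl-2H-chromen-6-yl)oxiran-2-yl][4-methoxy-2-(methoxymethoxy)phenyl]methanone (trans, racemic; one enantiomer drawn) | COCOc1cc(OC)ccc1C(=O)[C@H]1O[C@@H]1c1ccc2OC(C)(C)C=Cc2c1OC | intermediate
14 | 3-[4-methoxy-2-(methoxymethoxy)phenyl]-2-(5-methoxy-2,2-dimethyl-2H-chromen-6-yl)-3-oxopropanal (racemic, in equilibrium with its enol) | COCOc1cc(OC)ccc1C(=O)C(C=O)c1ccc2OC(C)(C)C=Cc2c1OC | intermediate
15 | 3-(2-hydroxy-4-methoxyphenyl)-2-(5-methoxy-2,2-dimethyl-2H-chromen-6-yl)-3-oxopropanal (racemic, enolisable, not isolated) | COc1ccc(C(=O)C(C=O)c2ccc3OC(C)(C)C=Cc3c2OC)c(O)c1 | intermediate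
16 | 2-hydroxy-7-methoxy-3-(5-methoxy-2,2-dimethyl-2H-chromen-6-yl)-2,3-dihydro-4H-chromen-4-one (racemic mixture of diastereomers, not isolated) | COc1ccc2C(=O)C(c3ccc4OC(C)(C)C=Cc4c3OC)C(O)Oc2c1 | intermediate
17 | 7-methoxy-3-(5-methoxy-2,2-dimethyl-2H-chromen-6-yl)-4H-chromen-4-one | COc1ccc2c(=O)c(-c3ccc4c(c3OC)C=CC(C)(C)O4)coc2c1 | target

## Step count and least certain steps

Total step count: 8. Longest linear sequence: 7 steps (steps 1, 2, 3, 5, 6, 7 and 8, from 1); step 4 is a one-step branch from 9.

**Step 2 (key step).** The most likely failure is protodeboronation of 3 at 90 °C outrunning the alkenyl transfer, because the iminium ion of a benzaldehyde flanked by two ortho substituents forms slowly. A second possibility is a 1,7-hydrogen shift in 5 from a methyl group to oxygen, which competes with ring closure. Fallback, from 2 back to 6: addition of excess (2-methylprop-1-en-1-yl)magnesium bromide to 2 in THF at 0 °C, where the first equivalent only deprotonates the phenol, should give the diol 4-bromo-2-(1-hydroxy-3-methylbut-2-en-1-yl)-3-methoxyphenol F1. Warming F1 in toluene with catalytic pyridinium p-toluenesulfonate dehydrates the ortho-hydroxybenzyl alcohol to the same ortho-quinone methide 5, which closes to 6. This replaces the boron-to-iminium transfer by a carbonyl addition and keeps only the pericyclic closure, the best-precedented part of the step.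

**Step 7.** Three processes threaten the rearrangement. The benzylic cation may be captured by the oxygen of the neighbouring acetal ether, with loss of the protecting group and closure to a flavanonol-type ring. The chromene alkene may be drawn into cationic oligomerisation. Hydride may migrate in place of aroyl. Fallback, from 6 and 9 directly to 17, replacing steps 3 to 8 by a cross-coupling:
- Bromine–lithium exchange on 6 (n-BuLi, THF, −78 °C) and quench with 2-isopropoxy-4,4,5,5-tetramethyl-1,3,2-dioxaborolane gives 2-(5-methoxy-2,2-dimethyl-2H-chromen-6-yl)-4,4,5,5-tetramethyl-1,3,2-dioxaborolane F2.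
- Heating 9 with N,N-dimethylformamide dimethyl acetal gives the enaminone (2E)-3-(dimethylamino)-1-(2-hydroxy-4-methoxyphenyl)prop-2-en-1-one F3.
- I2 in CHCl3 cyclises F3 with loss of the amine to 3-iodo-7-methoxy-4H-chromen-4-one F4.
- Suzuki–Miyaura coupling of F2 with F4 (Pd(dppf)Cl2, K2CO3, 1,4-dioxane/H2O, 80 °C) forms the C3–C1' bond and gives 17.

**Step 1.** The risk is poor site selectivity. Both open activated positions of 1 have one oxygen ortho and one para, so attack ortho to the hydroxyl (para to the methoxyl) and dibromination can compete with the wanted para attack. Fallback: this one leaves 1 aside, sets out from commercial 4-bromo-3-methoxyphenol F5 and rejoins the route at 2.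
- O-Alkylation of F5 (NaH, MeOCH2Cl) gives 1-bromo-2-methoxy-4-(methoxymethoxy)benzene F6.
- Directed ortho-metalation of F6 with lithium 2,2,6,6-tetramethylpiperidide in THF at −78 °C, at the position between the two oxygen substituents, followed by DMF, gives 3-bromo-2-methoxy-6-(methoxymethoxy)benzaldehyde F7. A lithium amide is used because it does not exchange the bromine.
- HCl in MeOH removes the acetal and gives 2.

Here the bromine position is fixed by the starting material and the formyl position by the two directing groups.

**Step 6.** Conjugate addition of hydroperoxide may be slow, because the β-carbon of 12 is deactivated by the 2,4-dioxygenated ring B. The benzylic epoxide may also be opened by solvent or hydroxide during reaction and purification. Fallback, from 10 and 8 back to 13, building the epoxide without an oxidant: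
- Enolisation of 10 with LiN(SiMe3)2 and trapping with Me3SiCl gives {1-[4-methoxy-2-(methoxymethoxy)phenyl]ethenyl}oxy(trimethyl)silane F8.
- N-Bromosuccinimide converts F8 under neutral conditions to 2-bromo-1-[4-methoxy-2-(methoxymethoxy)phenyl]ethan-1-one F9.
- Darzens condensation of F9 with 8 (NaOMe, MeOH, 0 °C) forms the Cα–Cβ bond and the epoxide C–O bond in one step and should give trans-13.

In either case 13 is best taken on crude into step 7.

## Further compounds

F1 | step 2 | 4-bromo-2-(1-hydroxy-3-methylbut-2-en-1-yl)-3-methoxyphenol (racemic) | COc1c(Br)ccc(O)c1C(O)C=C(C)C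
F2 | step 7 | 2-(5-methoxy-2,2-dimethyl-2H-chromen-6-yl)-4,4,5,5-tetramethyl-1,3,2-dioxaborolane | COc1c(B2OC(C)(C)C(C)(C)O2)ccc2OC(C)(C)C=Cc12
F3 | step 7 | (2E)-3-(dimethylamino)-1-(2-hydroxy-4-methoxyphenyl)prop-2-en-1-one | COc1ccc(C(=O)/C=C/N(C)C)c(O)c1
F4 | step 7 | 3-iodo-7-methoxy-4H-chromen-4-one | COc1ccc2c(=O)c(I)coc2c1
F5 | step 1 | 4-bromo-3-methoxyphenol (commercial) | COc1cc(O)ccc1Br
F6 | step 1 | 1-bromo-2-methoxy-4-(methoxymethoxy)benzene | COCOc1ccc(Br)c(OC)c1
F7 | step 1 | 3-bromo-2-methoxy-6-(methoxymethoxy)benzaldehyde | COCOc1ccc(Br)c(OC)c1C=O
F8 | step 6 | {1-[4-methoxy-2-(methoxymethoxy)phenyl]ethenyl}oxy(trimethyl)silane | C=C(O[Si](C)(C)C)c1ccc(OC)cc1OCOC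
F9 | step 6 | 2-bromo-1-[4-methoxy-2-(methoxymethoxy)phenyl]ethan-1-one | COCOc1cc(OC)ccc1C(=O)CBr
A1 | alternative 1 | 4-hydroxy-7-methoxy-3-(5-methoxy-2,2-dimethyl-2H-chromen-6-yl)-2H-chromen-2-one | COc1ccc2c(O)c(-c3ccc4OC(C)(C)C=Cc4c3OC)c(=O)oc2c1
A2 | alternative 1 | 3-methoxyphenol | COc1cccc(O)c1
A3 | alternative 1 | bis(2,4,6-trichlorophenyl) 2-(5-methoxy-2,2-dimethyl-2H-chromen-6-yl)propanedioate | COc1c(C(C(=O)Oc2c(Cl)cc(Cl)cc2Cl)C(=O)Oc2c(Cl)cc(Cl)cc2Cl)ccc2OC(C)(C)C=Cc12
A4 | alternative 2 | 3-[2-hydroxy-3-(3-methylbut-2-en-1-yl)-4-(triisopropylsilyloxy)phenyl]-7-methoxy-4H-chromen-4-one | COc1ccc2c(=O)c(-c3ccc(O[Si](C(C)C)(C(C)C)C(C)C)c(CC=C(C)C)c3O)coc2c1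
A5 | alternative 2 | (3E)-1-diazo-4-(7-methoxy-4-oxo-4H-chromen-3-yl)but-3-en-2-one | COc1ccc2c(=O)c(/C=C/C(=O)C=[N+]=[N-])coc2c1
A6 | alternative 2 | triisopropyl[(5-methylhex-4-en-1-yn-1-yl)oxy]silane | CC(C)=CCC#CO[Si](C(C)C)(C(C)C)C(C)C
A7 | alternative 3 | 2,2-dimethyl-7,8-dihydro-2H-chromen-5(6H)-one | CC1(C)C=CC2=C(CCCC2=O)O1
A8 | alternative 3 | cyclohexane-1,3-dione | O=C1CCCC(=O)C1
A9 | alternative 3 | 3-methylbut-2-enal | CC(C)=CC=O
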